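Assumption: atoms are numbered as in 2H-chromene (O1, C2, C3, C4, C4a, C5 to C8, C8a), Cα and Cβ are the diketone carbons bound to C6 and to ring B, and every chiral intermediate is racemic because the target has no stereocentre.

## Analysis of the target

Derrisdione A (28) is a 2,2-dimethyl-2H-chromene whose benzene ring A (C4a, C5, C6, C7, C8, C8a) carries no hydrogen. C5 bears a methoxy group, C6 a 1,2-diketone that ends in the 4-hydroxyphenyl ring B, C7 a free hydroxyl and C8 a prenyl group, while C8a and C4a hold the oxygen and the C4=C3 double bond of the pyran ring. There is no stereocentre, so the problem is one of regiochemistry and chemoselectivity only. The sensitive functions are the prenyl group next to the C7 hydroxyl (acid closes it to a chroman), the electron-rich chromene double bond, the 1,2-diketone (amines, hydroxide, benzilic-type rearrangement) and two phenols. The difficulty sits in ring A: a 1,3,5-trioxygenated benzene whose three oxygens must end as methyl ether, free phenol and ring ether, with an acyl carbon, a prenyl group and the pyran carbon between them. Substitution chemistry on such a ring meets O- versus C-alkylation, linear versus angular pyran fusion and a hindered acylation site between two oxygens. The plan rests on the strict alternation of these substituents: C4a, C5, C6 and C7 (H, OMe, carbon, O) form the pattern of a 4-chloro-3-methoxy-2-alkynylcyclobutenone, and C8a with C8 is an oxygenated alkene carbon next to a prenyl-bearing one. The diketone is treated as an oxidised diarylalkyne, a slim and inert group that can be carried at crowded C6 through the ring construction.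

## Retrosynthetic reasoning

The last two operations only uncover oxygens. Target 28 is traced to its C7 acetate 27 and then to the ring B methoxymethyl ether 26. The acetal is cleaved while the C7 oxygen is still acylated, so no free hydroxyl sits beside the prenyl group when acid is present. The acetate then leaves by cold basic methanolysis.

The two C=O bonds at Cα and Cβ of 26 are taken back to the triple bond of 25. A diketone would not survive the amine used to build the pyran or the organometallic steps, whereas a diarylalkyne is inert and small enough for the position between two oxygens. The forward reaction must oxygenate the alkyne in the presence of the prenyl and chromene double bonds. The C7 oxygen must be acylated first, because a free phenol next to an activated alkyne would close to a benzofuran.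

Acetate 25 comes from phenol 24, and the pyran ring of 24 is cut at O1–C2 and C4–C4a, giving resorcinol 21 and 3-methylbut-2-enal 22. The aldehyde supplies C2, C3, C4 and both methyl groups. C4a is the only unsubstituted ring carbon of 21 and only the C8a hydroxyl is ortho to it, so the condensation can give only one pyran. Diol 21 is the desilylation product of 20.

The central cut removes the C4a–C8a and C7–C8 bonds of ring A in 20. It leads to chlorocyclobutenone 9 (C4a, C5, C6, C7 with the methoxy and alkynyl groups in place) and alkenylstannane 17 (C8a with its silylated oxygen, C8 with the prenyl group). Any other pair of bonds would leave an oxygen or a carbon substituent to be introduced on a finished arene, where the positions compete. Here each ring atom has a defined origin, the three oxygens arrive as methyl ether, free phenol and silyl ether, and the prenyl group is attached before the ring exists. The forward reaction has to join C4a to C8a by cross-coupling and then close C7 to C8 by ring opening and electrocyclization.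

Chloride 9 is taken back to alcohol 8 and to cyclobutenedione 7, which comes from dimethyl squarate 4 and alkyne 3 by cutting the C6–Cα bond. Of the two carbonyls of 7, only the one beside the methoxy-bearing carbon is a plain ketone, so hydride should attack there. That places the leaving group on the future C4a and keeps the future C7 as the carbonyl.

Alkyne 3 is a one-carbon homologue of aldehyde 2, the methoxymethyl ether of 4-hydroxybenzaldehyde 1. The acetal tolerates the organolithium, hydride and palladium steps and is removed only at the end.

Stannane 17 is the syn adduct of tributyltin hydride 16 to silyl ynol ether 15, with tin on the oxygen-bearing carbon. Ynol ether 15 is the O-silylated ynolate of enyne 12, which is cut at its propargylic bond into prenyl bromide 10 and ethynylmagnesium bromide 11. The triisopropylsilyl group makes 15 and 17 stable enough to handle and is later removed without touching the methyl or methoxymethyl ethers.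

## Alternatives that were turned down

Alternative 1: Both bonds that flank the diketone (C6–Cα and Cβ–ring B) are cut, and the two carbonyl carbons come from the cyclic oxamide 1,4-dimethylpiperazine-2,3-dione A2.
- Forward key step: the finished ring A chromene 5-methoxy-7-(methoxymethoxy)-2,2-dimethyl-8-(3-methylbut-2-enyl)-2H-chromene A3 is lithiated at C6 between its two directing oxygens. The aryllithium adds once to A2, the chelated tetrahedral adduct persists, and 4-(methoxymethoxy)phenylmagnesium bromide A4 adds to the second carbonyl. Work-up releases derrisdione A bis(methoxymethyl) ether A1.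
- For it: the skeleton and the diketone oxidation level are reached in one flask, no oxidation is needed in the presence of the two alkenes, and C6–H of A3 is an ideal site for directed metalation. On convergence and on the length of the endgame it is stronger than the chosen plan.
- Against it: A3 is itself the hard part, a fully differentiated trioxygenated arene, so the regiochemical problem of ring A is only moved back to substitution chemistry. The di-ortho-substituted aryllithium must add exactly once to A2, and symmetric diketones from double addition are a structural risk. A1 needs acid to free two phenols, one of them beside the prenyl group.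
- Comparison: the chosen plan spends more steps after the key step, but it builds ring A with every position fixed by connectivity and uncovers the C7 hydroxyl under base.

Alternative 2: The diketone is seen as an isoflavone that has lost C2, and the isoflavone is cut at the Cβ–ring B bond by way of a chalcone.
- Forward key step: (E)-1-[4-(benzyloxy)-2-hydroxy-6-methoxyphenyl]-3-[4-(methoxymethoxy)phenyl]prop-2-en-1-one A6 is treated with thallium trinitrate A7 (trivalent thallium) in an alcohol. The aryl group shifts from the β to the α carbon, and acid closes the pyranone to 7-(benzyloxy)-5-methoxy-3-[4-(methoxymethoxy)phenyl]chromen-4-one A5.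
- For it: the sequence is classical, the starting materials are cheap, and the three ring A oxygens of A5 are also in three different states, so on oxygen differentiation it equals the chosen plan.
- Against it: C2 must be removed by oxidative cleavage of an enol ether double bond, which cannot be done once the prenyl and chromene alkenes are present. Both must therefore be introduced afterwards on an arene with two free positions, where C- versus O-prenylation and the site of pyran fusion compete. The thallium reagent is toxic, and the count of steps after A5 (cleavage, debenzylation, prenylation, chromenylation, deprotection) is high.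
- Comparison: the chosen plan places the prenyl group and the C6 carbon before ring A exists and so avoids both late substitutions.

Alternative 3: Ring A is cut at C4a–C5 and C8–C8a into a four-carbon acylketene O,S-acetal and a two-carbon acetate unit.
- Forward key step: the lithium enolate of methyl acetate A9 displaces the thiolate from the acetal carbon of 3-[methoxy(methylsulfanyl)methylidene]-1,1-dimethoxy-1-[4-(methoxymethoxy)phenyl]-8-methylnon-7-ene-2,4-dione A10. The enolate of the chain ketone then attacks the ester carbon and the ring aromatizes to 1-[2,4-dihydroxy-6-methoxy-3-(3-methylbut-2-enyl)phenyl]-2,2-dimethoxy-2-[4-(methoxymethoxy)phenyl]ethanone A8.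
- For it: it is also a de novo ring A synthesis with the prenyl group in place, and it carries the diketone at the right oxidation level as a monoketal. On that point it is stronger than the chosen plan, which needs a late alkyne oxidation.
- Against it: A10 is a crowded, unsymmetrical tricarbonyl derivative that needs a long preparation of its own. The ester enolate can add to either ketone instead of the acetal carbon, the methoxy group can leave in place of the thiolate, and the closing Claisen-type attack competes with aldol pathways. A8 carries two free hydroxyls that only hydrogen bonding tells apart.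
- Comparison: the chosen plan uses a coupling and electrocyclization sequence of a known type, with no competing sites in either partner, and gives three oxygens in three different states.

Key step: step 9

## Route

Step 1
Reactants: 1 4-hydroxybenzaldehyde
Product: 2 4-(methoxymethoxy)benzaldehyde
Conditions: MOMCl, i-Pr2NEt, CH2Cl2, 0 °C to rt
Reagents that add atoms: chloromethyl methyl ether, COCCl
Why: Williamson-type O-alkylation of the phenol by the reactive α-chloro ether; the aldehyde is untouched and the acetal is stable to the organolithium, hydride and palladium steps that follow.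

Step 2
Reactants: 2 4-(methoxymethoxy)benzaldehyde
Product: 3 1-ethynyl-4-(methoxymethoxy)benzene
Conditions: dimethyl (1-diazo-2-oxopropyl)phosphonate, K2CO3, MeOH, 0 °C to rt
Reagents that add atoms: dimethyl (1-diazo-2-oxopropyl)phosphonate, COP(=O)(OC)C(=[N+]=[N-])C(C)=O
Why: Seyferth–Gilbert homologation in the Ohira–Bestmann form: methanolysis frees the diazomethylphosphonate anion, olefination gives a diazoalkene, and loss of N2 with a 1,2-hydrogen shift gives the terminal alkyne under conditions that leave the acetal alone.

Step 3
Reactants: 3 1-ethynyl-4-(methoxymethoxy)benzene; 4 dimethyl squarate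
Product: 7 3-methoxy-4-{[4-(methoxymethoxy)phenyl]ethynyl}cyclobut-3-ene-1,2-dione, via lithium acetylide 5 (not isolated), via lithium alkoxide adduct 6 (not isolated)
Conditions: n-BuLi, THF, −78 °C; then 4, −78 °C; then (CF3CO)2O, −78 °C; aq. NH4Cl, to rt
Reagents that add atoms: water, O
Why: 1,2-addition of the acetylide to one of the two equivalent carbonyls of the squarate, then the standard squarate-to-cyclobutenedione rearrangement: the trifluoroacetylated tertiary alkoxide ionizes with help from the vinylogous methoxy group, the aqueous quench adds at the methoxy-bearing carbon, and methanol is lost.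

Step 4
Reactants: 7 3-methoxy-4-{[4-(methoxymethoxy)phenyl]ethynyl}cyclobut-3-ene-1,2-dione
Product: 8 4-hydroxy-3-methoxy-2-{[4-(methoxymethoxy)phenyl]ethynyl}cyclobut-2-en-1-one (racemic)
Conditions: LiAl(Ot-Bu)3H, THF, −78 °C; H2O work-up
Reagents that add atoms: none
Why: The carbonyl beside the methoxy-bearing carbon is a plain ketone, whereas the other is the carbonyl of a vinylogous ester, so the bulky alkoxyaluminium hydride should add 1,2 to the former at low temperature, as is usual for 3-alkoxycyclobutenediones; the new centre is racemic and is erased in step 9.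

Step 5
Reactants: 8 4-hydroxy-3-methoxy-2-{[4-(methoxymethoxy)phenyl]ethynyl}cyclobut-2-en-1-one
Product: 9 4-chloro-3-methoxy-2-{[4-(methoxymethoxy)phenyl]ethynyl}cyclobut-2-en-1-one (racemic)
Conditions: PPh3, CCl4, CH2Cl2, 0 °C to rt
Reagents that add atoms: carbon tetrachloride, ClC(Cl)(Cl)Cl
Why: Appel reaction: chloride displaces the alkoxyphosphonium group at a carbon that is both allylic and alpha to the ketone, and the neutral medium avoids the acid-promoted loss of methanol from 8; the chloride is used without storage.

Step 6
Reactants: 10 prenyl bromide (1-bromo-3-methylbut-2-ene); 11 ethynylmagnesium bromide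
Product: 12 5-methylhex-4-en-1-yne
Conditions: CuCl (5 mol %), THF, 0 °C to rt, excess 11
Reagents that add atoms: none
Why: Copper-catalysed allylic substitution of a primary allylic bromide by an alkynyl Grignard reagent; attack at the unhindered α carbon should give the skipped enyne rather than the tertiary SN2′ isomer, and excess 11 suppresses double alkylation.

Step 7
Reactants: 12 5-methylhex-4-en-1-yne
Product: 15 triisopropyl[(5-methylhex-4-en-1-yn-1-yl)oxy]silane, via lithium acetylide 13 (not isolated), via lithium ynolate 14 (not isolated)
Conditions: n-BuLi, THF, −78 °C; LiOOt-Bu (from t-BuOOH and LiN(SiMe3)2), −78 to 0 °C; TIPSOTf, −78 to 0 °C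
Reagents that add atoms: tert-butyl hydroperoxide, CC(C)(C)OO; triisopropylsilyl trifluoromethanesulfonate, CC(C)[Si](OS(=O)(=O)C(F)(F)F)(C(C)C)C(C)C
Why: Oxidation of a lithium acetylide by lithium tert-butyl peroxide gives the lithium ynolate, which the bulky silyl triflate traps on oxygen as the silyl ynol ether; deprotonation at −78 °C is selective for the sp C–H over the doubly activated CH2.

Step 8
Reactants: 15 triisopropyl[(5-methylhex-4-en-1-yn-1-yl)oxy]silane; 16 tributyltin hydride
Product: 17 (E)-tributyl[5-methyl-1-(triisopropylsilyloxy)hexa-1,4-dien-1-yl]stannane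
Conditions: Pd(PPh3)4 (2 mol %), THF, 0 °C to rt
Reagents that add atoms: none
Why: Palladium-catalysed hydrostannation of an ynol ether is a syn addition that places tin on the oxygen-bearing carbon, as with 1-alkoxyalkynes and ynamides; this gives the (E) isomer with tin trans to the CH2 group, and the trisubstituted alkene does not react.

Step 9
Reactants: 9 4-chloro-3-methoxy-2-{[4-(methoxymethoxy)phenyl]ethynyl}cyclobut-2-en-1-one; 17 (E)-tributyl[5-methyl-1-(triisopropylsilyloxy)hexa-1,4-dien-1-yl]stannane
Product: 20 3-methoxy-2-{[4-(methoxymethoxy)phenyl]ethynyl}-6-(3-methylbut-2-enyl)-5-(triisopropylsilyloxy)phenol, via 4-alkenylcyclobutenone 18 (not isolated), via dienylketene 19 (not isolated)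
Conditions: Pd(PPh3)4 (5 mol %), 1,4-dioxane, 50 °C; then 100 °C
Reagents that add atoms: none
Why: Zerovalent palladium inserts into the allylic, α-keto C–Cl bond of 9; transmetalation with 17 and reductive elimination at the unsubstituted terminus (the other terminus carries the alkynyl group) form the C4a–C8a bond with retention of alkene geometry and give 18. On heating, 18 undergoes thermal conrotatory 4π opening of the four-membered ring (the C7–C4a bond breaks) to the dienylketene 19. The ketene carbon (future C7) and the alkene carbon that carries the prenyl CH2 (future C8) then close by a thermal disrotatory 6π electrocyclization, an all-carbon six-membered closure of a hexatriene, and the cyclohexadienone tautomerizes to phenol 20. The closest known reaction type is the Stille coupling of 4-chlorocyclobutenones with alkenyl- and arylstannanes followed by ring opening and electrocyclization to phenols. No stereocentre is formed and the racemic centre of 9 disappears. Regiochemistry follows from connectivity alone: the ketene oxygen becomes the free C7 hydroxyl, the squarate methoxy stays at C5, the stannane oxygen arrives as the C8a silyl ether, the alkyne sits at C6 and the prenyl group at C8. Only the ring-opened rotamer with the alkenyl group turned toward the ketene can close, and because the opening is reversible the other rotamer returns to 18 and is drawn through; the syn geometry of 17 puts H rather than the CH2 group on the inside of the closing terminus. The step needs selectivity for the C–Cl bond over the alkyne and the silyl enol ether, which base-free conditions and a coupling temperature below the ring-opening threshold of 9 should secure.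

Step 10
Reactants: 20 3-methoxy-2-{[4-(methoxymethoxy)phenyl]ethynyl}-6-(3-methylbut-2-enyl)-5-(triisopropylsilyloxy)phenol
Product: 21 5-methoxy-4-{[4-(methoxymethoxy)phenyl]ethynyl}-2-(3-methylbut-2-enyl)benzene-1,3-diol
Conditions: Bu4NF, AcOH, THF, 0 °C
Reagents that add atoms: none
Why: Fluoride cleaves the aryl silyl ether within minutes at 0 °C; buffering with acetic acid keeps the C7 phenoxide concentration low so that 5-endo attack on the neighbouring alkyne does not start, and the acetal is inert.

Step 11
Reactants: 21 5-methoxy-4-{[4-(methoxymethoxy)phenyl]ethynyl}-2-(3-methylbut-2-enyl)benzene-1,3-diol; 22 3-methylbut-2-enal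
Product: 24 5-methoxy-6-{[4-(methoxymethoxy)phenyl]ethynyl}-2,2-dimethyl-8-(3-methylbut-2-enyl)-2H-chromen-7-ol, via ortho-quinone methide 23 (not isolated)
Conditions: ethylenediammonium diacetate (20 mol %), toluene, 80 °C
Reagents that add atoms: none
Why: Amine-salt-catalysed condensation of the resorcinol with the enal at C4a, the only unsubstituted ring carbon, gives an ortho-quinone methide that closes by oxa-6π electrocyclization onto the C8a oxygen (formal [3+3] chromenylation); the C7 hydroxyl is para to C4a and cannot form a six-membered ring, so only the desired pyran can arise.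

Step 12
Reactants: 24 5-methoxy-6-{[4-(methoxymethoxy)phenyl]ethynyl}-2,2-dimethyl-8-(3-methylbut-2-enyl)-2H-chromen-7-ol
Product: 25 5-methoxy-6-{[4-(methoxymethoxy)phenyl]ethynyl}-2,2-dimethyl-8-(3-methylbut-2-enyl)-2H-chromen-7-yl acetate
Conditions: Ac2O, pyridine, DMAP (cat.), CH2Cl2, 0 °C to rt
Reagents that add atoms: acetic anhydride, CC(=O)OC(C)=O
Why: DMAP-catalysed acylation of the only free hydroxyl; the acetate removes the nucleophile that would otherwise add to the palladium-activated alkyne in the next step.

Step 13
Reactants: 25 5-methoxy-6-{[4-(methoxymethoxy)phenyl]ethynyl}-2,2-dimethyl-8-(3-methylbut-2-enyl)-2H-chromen-7-yl acetate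
Product: 26 1-[7-acetoxy-5-methoxy-2,2-dimethyl-8-(3-methylbut-2-enyl)-2H-chromen-6-yl]-2-[4-(methoxymethoxy)phenyl]ethane-1,2-dione
Conditions: PdCl2 (10 mol %), DMSO, 120–140 °C
Reagents that add atoms: dimethyl sulfoxide, CS(C)=O
Why: Dioxygenation of a diarylalkyne by DMSO under divalent palladium catalysis (two Wacker-type attacks of the sulfoxide oxygen on the metal-bound alkyne, each releasing dimethyl sulfide) is a known route to benzils; the internal trisubstituted and disubstituted alkenes are poor substrates in the absence of water, and the acylated C7 oxygen cannot cyclize.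

Step 14
Reactants: 26 1-[7-acetoxy-5-methoxy-2,2-dimethyl-8-(3-methylbut-2-enyl)-2H-chromen-6-yl]-2-[4-(methoxymethoxy)phenyl]ethane-1,2-dione
Product: 27 1-[7-acetoxy-5-methoxy-2,2-dimethyl-8-(3-methylbut-2-enyl)-2H-chromen-6-yl]-2-(4-hydroxyphenyl)ethane-1,2-dione
Conditions: 2 M aq. HCl, THF, 40 °C
Reagents that add atoms: none
Why: Acid-catalysed hydrolysis of the aryl methoxymethyl acetal; the C7 acetate is kept so that no free hydroxyl sits beside the prenyl group while acid is present, and an alcohol-free medium disfavours ester exchange (any acetate lost here already gives 28).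

Step 15
Reactants: 27 1-[7-acetoxy-5-methoxy-2,2-dimethyl-8-(3-methylbut-2-enyl)-2H-chromen-6-yl]-2-(4-hydroxyphenyl)ethane-1,2-dione
Product: 28 derrisdione A, 1-[7-hydroxy-5-methoxy-2,2-dimethyl-8-(3-methylbut-2-enyl)-2H-chromen-6-yl]-2-(4-hydroxyphenyl)ethane-1,2-dione
Conditions: K2CO3, MeOH, 0 °C; aq. NH4Cl
Reagents that add atoms: none
Why: Base-catalysed methanolysis of the activated aryl acetate at 0 °C; the short, cold exposure and the ring B phenoxide, which lowers the electrophilicity of the diketone, should keep benzilic-type rearrangement from competing.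

## Compound list

1 | 4-hydroxybenzaldehyde | O=Cc1ccc(O)cc1 | starting material
2 | 4-(methoxymethoxy)benzaldehyde | COCOc1ccc(C=O)cc1 | intermediate
3 | 1-ethynyl-4-(methoxymethoxy)benzene | COCOc1ccc(C#C)cc1 | intermediate
4 | dimethyl squarate (3,4-dimethoxycyclobut-3-ene-1,2-dione) | COC1=C(OC)C(=O)C1=O | starting material
5 | {[4-(methoxymethoxy)phenyl]ethynyl}lithium | [Li]C#Cc1ccc(OCOC)cc1 | intermediate (not isolated)
6 | lithium 2,3-dimethoxy-1-{[4-(methoxymethoxy)phenyl]ethynyl}-4-oxocyclobut-2-en-1-olate (racemic) | [Li+].[O-]C1(C#Cc2ccc(OCOC)cc2)C(OC)=C(OC)C1=O | intermediate (not isolated)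
7 | 3-methoxy-4-{[4-(methoxymethoxy)phenyl]ethynyl}cyclobut-3-ene-1,2-dione | COCOc1ccc(cc1)C#CC1=C(OC)C(=O)C1=O | intermediate
8 | 4-hydroxy-3-methoxy-2-{[4-(methoxymethoxy)phenyl]ethynyl}cyclobut-2-en-1-one (racemic) | COCOc1ccc(cc1)C#CC1=C(OC)C(O)C1=O | intermediate
9 | 4-chloro-3-methoxy-2-{[4-(methoxymethoxy)phenyl]ethynyl}cyclobut-2-en-1-one (racemic) | COCOc1ccc(cc1)C#CC1=C(OC)C(Cl)C1=O | intermediate
10 | prenyl bromide (1-bromo-3-methylbut-2-ene) | CC(C)=CCBr | starting material
11 | ethynylmagnesium bromide | C#C[Mg]Br | starting material
12 | 5-methylhex-4-en-1-yne | C#CCC=C(C)C | intermediate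
13 | (5-methylhex-4-en-1-yn-1-yl)lithium | [Li]C#CCC=C(C)C | intermediate (not isolated)
14 | lithium 5-methylhex-4-en-1-yn-1-olate | [Li+].[O-]C#CCC=C(C)C | intermediate (not isolated)
15 | triisopropyl[(5-methylhex-4-en-1-yn-1-yl)oxy]silane | CC(C)[Si](OC#CCC=C(C)C)(C(C)C)C(C)C | intermediate
16 | tributyltin hydride | CCCC[SnH](CCCC)CCCC | starting material
17 | (E)-tributyl[5-methyl-1-(triisopropylsilyloxy)hexa-1,4-dien-1-yl]stannane | CC(C)[Si](O/C(=C\CC=C(C)C)[Sn](CCCC)(CCCC)CCCC)(C(C)C)C(C)C | intermediate
18 | 3-methoxy-2-{[4-(methoxymethoxy)phenyl]ethynyl}-4-[(1Z)-5-methyl-1-(triisopropylsilyloxy)hexa-1,4-dien-1-yl]cyclobut-2-en-1-one (racemic) | COCOc1ccc(cc1)C#CC1=C(OC)C(C1=O)/C(O[Si](C(C)C)(C(C)C)C(C)C)=C/CC=C(C)C | intermediate (not isolated)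
19 | (3E,5Z)-3-methoxy-2-{[4-(methoxymethoxy)phenyl]ethynyl}-9-methyl-5-(triisopropylsilyloxy)deca-1,3,5,8-tetraen-1-one | O=C=C(C#Cc1ccc(OCOC)cc1)/C(OC)=C\C(O[Si](C(C)C)(C(C)C)C(C)C)=C\CC=C(C)C | intermediate (not isolated)
20 | 3-methoxy-2-{[4-(methoxymethoxy)phenyl]ethynyl}-6-(3-methylbut-2-enyl)-5-(triisopropylsilyloxy)phenol | COc1cc(O[Si](C(C)C)(C(C)C)C(C)C)c(CC=C(C)C)c(O)c1C#Cc1ccc(OCOC)cc1 | intermediate
21 | 5-methoxy-4-{[4-(methoxymethoxy)phenyl]ethynyl}-2-(3-methylbut-2-enyl)benzene-1,3-diol | COc1cc(O)c(CC=C(C)C)c(O)c1C#Cc1ccc(OCOC)cc1 | intermediate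
22 | 3-methylbut-2-enal | CC(C)=CC=O | starting material
23 | (2Z)-5-hydroxy-3-methoxy-4-{[4-(methoxymethoxy)phenyl]ethynyl}-6-(3-methylbut-2-enyl)-2-(3-methylbut-2-enylidene)cyclohexa-3,5-dien-1-one | COC1=C(C#Cc2ccc(OCOC)cc2)C(O)=C(CC=C(C)C)C(=O)/C1=C\C=C(C)C | intermediate (not isolated)
24 | 5-methoxy-6-{[4-(methoxymethoxy)phenyl]ethynyl}-2,2-dimethyl-8-(3-methylbut-2-enyl)-2H-chromen-7-ol | COc1c2c(c(CC=C(C)C)c(O)c1C#Cc1ccc(OCOC)cc1)OC(C)(C)C=C2 | intermediate
25 | 5-methoxy-6-{[4-(methoxymethoxy)phenyl]ethynyl}-2,2-dimethyl-8-(3-methylbut-2-enyl)-2H-chromen-7-yl acetate | COc1c2c(c(CC=C(C)C)c(OC(C)=O)c1C#Cc1ccc(OCOC)cc1)OC(C)(C)C=C2 | intermediate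
26 | 1-[7-acetoxy-5-methoxy-2,2-dimethyl-8-(3-methylbut-2-enyl)-2H-chromen-6-yl]-2-[4-(methoxymethoxy)phenyl]ethane-1,2-dione | COc1c2c(c(CC=C(C)C)c(OC(C)=O)c1C(=O)C(=O)c1ccc(OCOC)cc1)OC(C)(C)C=C2 | intermediate
27 | 1-[7-acetoxy-5-methoxy-2,2-dimethyl-8-(3-methylbut-2-enyl)-2H-chromen-6-yl]-2-(4-hydroxyphenyl)ethane-1,2-dione | COc1c2c(c(CC=C(C)C)c(OC(C)=O)c1C(=O)C(=O)c1ccc(O)cc1)OC(C)(C)C=C2 | intermediate
28 | derrisdione A, 1-[7-hydroxy-5-methoxy-2,2-dimethyl-8-(3-methylbut-2-enyl)-2H-chromen-6-yl]-2-(4-hydroxyphenyl)ethane-1,2-dione | COc1c2c(c(CC=C(C)C)c(O)c1C(=O)C(=O)c1ccc(O)cc1)OC(C)(C)C=C2 | target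

## Step count and least certain steps

Total: 15 steps. Longest linear sequence: 12 steps (steps 1 to 5, then 9 to 15, from 1). The stannane branch (steps 6 to 8) joins at step 9.

Step 9 (key step). The hindered α-silyloxy stannane may transmetalate too slowly, so that destannylation of 17 or thermal decay of 9 overtakes the coupling. At 100 °C residual palladium may also cycloisomerize the new ortho-alkynylphenol.
- Fallback: a thermal Danheiser benzannulation that needs no tin and no palladium, setting out from 9 and from the ynol ether 15 and returning at 21.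
- Chloride 9 is reduced with zinc, acetic acid and TMEDA in ethanol to 3-methoxy-2-{[4-(methoxymethoxy)phenyl]ethynyl}cyclobut-2-en-1-one F1.
- Heating F1 with 15 in toluene at 80–110 °C should open it to a vinylketene that adds to the ynol ether. The new cyclobutenone opens and closes again to 5-methoxy-4-{[4-(methoxymethoxy)phenyl]ethynyl}-2-(3-methylbut-2-enyl)-3-(triisopropylsilyloxy)phenol F2.
- F2 carries the silyl group on the other oxygen than 20, but buffered fluoride converts both to the same diol 21.

Step 8. Tin may add in part to the distal alkyne carbon, or the silyl enol ether stannane may be protonated and lose tin during isolation.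
- Fallback: an acylstannane route from 12 that returns at 17.
- Hydroboration of the terminal alkyne of 12 with dicyclohexylborane and oxidation with NaBO3 gives 5-methylhex-4-enal F3.
- Addition of Bu3SnLi (from 16 and LiN(i-Pr)2) and oxidation of the alkoxide in the flask with 1,1′-(azodicarbonyl)dipiperidine gives tributyl(5-methylhex-4-enoyl)stannane F4.
- Enolization with LiN(i-Pr)2 and O-silylation with TIPSOTf at −78 °C should give 17, since the bulky stannyl group favours the enolate with the chain cis to oxygen.

Step 11. Under warm amine catalysis the free C7 phenol may add to the neighbouring alkyne (benzofuran formation), or the condensation at the crowded C4a may stall.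
- Fallback: an aryl propargyl ether Claisen sequence from 20, with the C7 oxygen masked throughout, returning at 25.
- Acetylation of 20 (Ac2O, pyridine, DMAP) gives 3-methoxy-2-{[4-(methoxymethoxy)phenyl]ethynyl}-6-(3-methylbut-2-enyl)-5-(triisopropylsilyloxy)phenyl acetate F5.
- Buffered fluoride (Bu4NF, AcOH) gives 3-hydroxy-5-methoxy-6-{[4-(methoxymethoxy)phenyl]ethynyl}-2-(3-methylbut-2-enyl)phenyl acetate F6.
- Copper-catalysed O-alkylation with 2-methylbut-3-yn-2-yl methyl carbonate (CuCl2 catalytic, DBU, MeCN, 0 °C) gives 5-methoxy-6-{[4-(methoxymethoxy)phenyl]ethynyl}-2-(3-methylbut-2-enyl)-3-[(2-methylbut-3-yn-2-yl)oxy]phenyl acetate F7.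
- Heating F7 in xylene at 140 °C (Claisen rearrangement to C4a, hydrogen shift, oxa-6π closure) gives 25.

Step 13. The di-ortho-substituted alkyne may react so slowly that divalent palladium attacks the chromene or prenyl double bond at the temperature required, or the neighbouring acetate may take part and divert the oxypalladation.
- Fallback: oxygenate the alkyne before the pyran ring exists and build the pyran on the diketone, setting out from 21 and returning at 28.
- Acetylation of both hydroxyls of 21 gives 5-methoxy-4-{[4-(methoxymethoxy)phenyl]ethynyl}-2-(3-methylbut-2-enyl)-1,3-phenylene diacetate F8.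
- PdCl2 in DMSO, now with the prenyl group as the only other π bond, gives 5-methoxy-4-{2-[4-(methoxymethoxy)phenyl]-2-oxoacetyl}-2-(3-methylbut-2-enyl)-1,3-phenylene diacetate F9.
- K2CO3 in MeOH at 0 °C gives 1-[2,4-dihydroxy-6-methoxy-3-(3-methylbut-2-enyl)phenyl]-2-[4-(methoxymethoxy)phenyl]ethane-1,2-dione F10.
- Chromenylation with 22 in pyridine at 120 °C, a tertiary amine that cannot condense with the diketone, gives 1-[7-hydroxy-5-methoxy-2,2-dimethyl-8-(3-methylbut-2-enyl)-2H-chromen-6-yl]-2-[4-(methoxymethoxy)phenyl]ethane-1,2-dione F11. The C7 hydroxyl is chelated by the ketone and only the C8a oxygen can close onto C4a.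
- Mild aqueous HCl in THF then frees the ring B phenol and gives 28.

## Further compounds

F1 | step 9 | 3-methoxy-2-{[4-(methoxymethoxy)phenyl]ethynyl}cyclobut-2-en-1-one | COCOc1ccc(cc1)C#CC1=C(OC)CC1=O
F2 | step 9 | 5-methoxy-4-{[4-(methoxymethoxy)phenyl]ethynyl}-2-(3-methylbut-2-enyl)-3-(triisopropylsilyloxy)phenol | COc1cc(O)c(CC=C(C)C)c(O[Si](C(C)C)(C(C)C)C(C)C)c1C#Cc1ccc(OCOC)cc1
F3 | step 8 | 5-methylhex-4-enal | CC(C)=CCCC=O
F4 | step 8 | tributyl(5-methylhex-4-enoyl)stannane | CCCC[Sn](CCCC)(CCCC)C(=O)CCC=C(C)C
F5 | step 11 | 3-methoxy-2-{[4-(methoxymethoxy)phenyl]ethynyl}-6-(3-methylbut-2-enyl)-5-(triisopropylsilyloxy)phenyl acetate | COc1cc(O[Si](C(C)C)(C(C)C)C(C)C)c(CC=C(C)C)c(OC(C)=O)c1C#Cc1ccc(OCOC)cc1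
F6 | step 11 | 3-hydroxy-5-methoxy-6-{[4-(methoxymethoxy)phenyl]ethynyl}-2-(3-methylbut-2-enyl)phenyl acetate | COc1cc(O)c(CC=C(C)C)c(OC(C)=O)c1C#Cc1ccc(OCOC)cc1
F7 | step 11 | 5-methoxy-6-{[4-(methoxymethoxy)phenyl]ethynyl}-2-(3-methylbut-2-enyl)-3-[(2-methylbut-3-yn-2-yl)oxy]phenyl acetate | COc1cc(OC(C)(C)C#C)c(CC=C(C)C)c(OC(C)=O)c1C#Cc1ccc(OCOC)cc1
F8 | step 13 | 5-methoxy-4-{[4-(methoxymethoxy)phenyl]ethynyl}-2-(3-methylbut-2-enyl)-1,3-phenylene diacetate | COc1cc(OC(C)=O)c(CC=C(C)C)c(OC(C)=O)c1C#Cc1ccc(OCOC)cc1
F9 | step 13 | 5-methoxy-4-{2-[4-(methoxymethoxy)phenyl]-2-oxoacetyl}-2-(3-methylbut-2-enyl)-1,3-phenylene diacetate | COc1cc(OC(C)=O)c(CC=C(C)C)c(OC(C)=O)c1C(=O)C(=O)c1ccc(OCOC)cc1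
F10 | step 13 | 1-[2,4-dihydroxy-6-methoxy-3-(3-methylbut-2-enyl)phenyl]-2-[4-(methoxymethoxy)phenyl]ethane-1,2-dione | COc1cc(O)c(CC=C(C)C)c(O)c1C(=O)C(=O)c1ccc(OCOC)cc1
F11 | step 13 | 1-[7-hydroxy-5-methoxy-2,2-dimethyl-8-(3-methylbut-2-enyl)-2H-chromen-6-yl]-2-[4-(methoxymethoxy)phenyl]ethane-1,2-dione | COc1c2c(c(CC=C(C)C)c(O)c1C(=O)C(=O)c1ccc(OCOC)cc1)OC(C)(C)C=C2
A1 | alternative 1 | derrisdione A bis(methoxymethyl) ether | COc1c2c(c(CC=C(C)C)c(OCOC)c1C(=O)C(=O)c1ccc(OCOC)cc1)OC(C)(C)C=C2
A2 | alternative 1 | 1,4-dimethylpiperazine-2,3-dione | CN1CCN(C)C(=O)C1=O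
A3 | alternative 1 | 5-methoxy-7-(methoxymethoxy)-2,2-dimethyl-8-(3-methylbut-2-enyl)-2H-chromene | COc1cc(OCOC)c(CC=C(C)C)c2OC(C)(C)C=Cc12
A4 | alternative 1 | 4-(methoxymethoxy)phenylmagnesium bromide | COCOc1ccc([Mg]Br)cc1
A5 | alternative 2 | 7-(benzyloxy)-5-methoxy-3-[4-(methoxymethoxy)phenyl]chromen-4-one | COc1cc(OCc2ccccc2)cc2occ(-c3ccc(OCOC)cc3)c(=O)c12
A6 | alternative 2 | (E)-1-[4-(benzyloxy)-2-hydroxy-6-methoxyphenyl]-3-[4-(methoxymethoxy)phenyl]prop-2-en-1-one | COc1cc(OCc2ccccc2)cc(O)c1C(=O)/C=C/c1ccc(OCOC)cc1
A7 | alternative 2 | thallium trinitrate | [Tl+3].[O-][N+](=O)[O-].[O-][N+](=O)[O-].[O-][N+](=O)[O-]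
A8 | alternative 3 | 1-[2,4-dihydroxy-6-methoxy-3-(3-methylbut-2-enyl)phenyl]-2,2-dimethoxy-2-[4-(methoxymethoxy)phenyl]ethanone | COc1cc(O)c(CC=C(C)C)c(O)c1C(=O)C(OC)(OC)c1ccc(OCOC)cc1
A9 | alternative 3 | methyl acetate | COC(C)=O
A10 | alternative 3 | 3-[methoxy(methylsulfanyl)methylidene]-1,1-dimethoxy-1-[4-(methoxymethoxy)phenyl]-8-methylnon-7-ene-2,4-dione | COC(SC)=C(C(=O)CCC=C(C)C)C(=O)C(OC)(OC)c1ccc(OCOC)cc1
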